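The runs are calculated with constants of no real substance; scatter was added.

The slowness of the solid electrophile is what you take over at this bench.

| flask | solid electrophile | nucleophile | free base | remark | time |
|---|---|---|---|---|---|
| winter | 0.020 M | 0.024 M | 0.084 M | run made earlier |  |
| midnight | 0.020 M | 0.024 M | 0.13 M | run made earlier |  |
| noon | 0.020 M | 0.036 M | 0.060 M | run made earlier |  |
| flask | 0.020 M | 0.0240 M | 0.0600 M |  | 2.0 h |

- winter (time / h: solid electrophile / %, target / %): 0.200: 97.5, 1.9; 0.417: 90.6, 3.9; 1.00: 80.0, 10.6; 2.50: 54.2, 29.1
- midnight (time / h: solid electrophile / %, target / %): 0.200: 95.9, 2.6; 0.417: 92.0, 4.4; 1.00: 78.4, 12.2; 2.50: 53.9, 25.7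
- noon (time / h: solid electrophile / %, target / %): 0.333: 93.0, 3.1; 0.833: 81.8, 9.6; 1.50: 70.8, 22.3; 2.50: 52.4, 33.5

(standard deviation of a reading: 1 percentage point)

- solid electrophile is a solid; its amount is given per volume of the solution
- the earlier runs were read with a standard deviation of 1 percentage point
- steps that have been proposed: 2 nucleophile -> self-condensation product; nucleophile + acid set free <-> protonated nucleophile; solid electrophile <-> electrophile; acid set free + free base <-> salt of the base; electrophile + nucleophile -> acid set free + target
- at the start none of the solid electrophile is in solution
- what has only dissolved of solid electrophile counts as not reacted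
- the earlier runs do not show how much of nucleophile is bound; that part of a forecast is a guess

1. part of the solid electrophile that has reacted (what has only dissolved counts as not reacted) at 2.0 h
2. share of the unused nucleophile that is free and not bound as protonated nucleophile, at 2.0 h

In the winter run the solid fell to 54.2% by 2.50 h, which gives 0.00366 M h⁻¹: call this D, the solid electrophile lost per litre of solution per hour. The midnight run, with 0.13 M of free base against winter's 0.084 M, stood at 53.9%, so leave the free base alone. I read the loss as zero order in the charge, but that is untested, since these runs share 0.020 M.

When you come at 2.0 h, I expect 36.6% of this flask's charge to have left the solid. At its reading at 2.50 h, winter held 63.5% of its lost solid as target; borrowing that share for this flask, I estimate 23.3% reacted. The forecast is lower, at 20.5%, and puts 88% of the unused nucleophile free: “If the nucleophile's basicity is comparable, most stays free”.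

The flask gives 24.2% reacted and 60.3% free, below the forecast's figure.

    2 nucleophile → self-condensation product (k = 7.20 M⁻¹ h⁻¹)
    nucleophile + acid set free ⇌ protonated nucleophile, settled at all times (K = 4.10 × 10⁵ M⁻¹)
    solid electrophile ⇌ electrophile, rate k3*(cs3 - [electrophile]) while solid is left; crystals form when [electrophile] > cs3 (solubility = 10.0 mM, k = 0.440 h⁻¹)
    acid set free + free base ⇌ salt of the base, settled at all times (K = 29.0 M⁻¹)
    electrophile + nucleophile → acid set free + target (k = 120 M⁻¹ h⁻¹)

The flask's solid stood at 63.0%, a loss of 0.00741 M against 0.00732 M from D. At that time electrophile was made 1.45 times as fast as it was used up, and it stood at 12.8%. The neighbour flask charged with 0.050 M of solid electrophile, otherwise this recipe, lost 0.00741 M of solid, against the same 0.00732 M from D, and reached 9.70% reacted.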